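(All runs were computed with constants of no real substance, and the scatter is random.)

- Hold theta and beta at 40 °C and read each at its own time: substrate pairs up into target, and one target counts as two substrate units.

| flask | substrate | temperature | remark | time |
|---|---|---|---|---|
| green | 0.15 M | 35 °C | run made earlier |  |
| grey | 0.24 M | 46 °C | run made earlier |  |
| theta | 0.10 M | 40 °C |  | 6.0 min |
| beta | 0.20 M | 40 °C |  | 2.0 min |

| run | time / min | target / % | substrate / % |
|---|---|---|---|
| green | 1.50 | 69.0 | 18.0 |
| green | 3.00 | 76.5 | 11.1 |
| green | 5.00 | 80.6 | 9.2 |
| green | 6.00 | 82.2 | 7.7 |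
| grey | 1.50 | 80.6 | 8.2 |
| grey | 3.00 | 84.4 | 6.2 |
| grey | 5.00 | 86.1 | 3.9 |
| grey | 6.00 | 86.8 | 2.7 |

(standard deviation of a reading: 0.5 percentage points)

1. the winner by amount of target, in percent of the substrate charged; "neither" if no more than 2 percentage points parts them (theta / beta / neither)
2. how much target is there at the end, in percent of the substrate charged: theta
3. how much target is there at the end, in percent of the substrate charged: beta

- percent here means substrate units held: one target counts as two

- Green and grey at their last readings average 10.3% unseen: this is the unseen share, charge less target less substrate read, the gap in the mass balance.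
- By my own reckoning, target in theta and in beta should end under a ceiling of 89.7%, and below it by whatever substrate remains.
- The approach is not over at the last readings: green still holds 7.7% substrate and grey 2.7%.
- Keep the bath at 40 °C and add nothing: the share was read between 35 °C and 46 °C, on flasks left to run.
- The forecast gives theta 80.8% (78.5% to 83.5%) and beta 77.5% (75% to 80%), with theta as winner, and reads the balance of the earlier runs as “about 10% is lost to a side path”.

    2 substrate → target (k = 11.0 M⁻¹ min⁻¹, Ea = 50.0 kJ mol⁻¹)
    target ⇌ isomer of the product (K = 1.20, k = 0.00740 min⁻¹, Ea = 104 kJ mol⁻¹, ΔH = 8.00 kJ mol⁻¹)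
    substrate ⇌ dormant form (K = 0.770, k = 0.430 min⁻¹, Ea = 86.0 kJ mol⁻¹, ΔH = −8.00 kJ mol⁻¹)
    substrate → decomposition product (k = 1.80 × 10⁻⁴ min⁻¹, Ea = 110 kJ mol⁻¹)
    (constants at 40 °C)

- Theta ends at 78.4% and beta at 78.8%, so the verdict is neither: 0.40 percentage points apart against a margin of 2 points. The unseen share is 12.1% in theta, made of dormant form at 9.20%, isomer of the product at 2.92% and decomposition product at 0.0210%, and 11.2% in beta. Theta's share is larger than the 10.3% carried over. Theta has not come to rest at 6.0 min, and the relaxation half-life between target and isomer of the product in theta, 51.1 min, is longer than that time. At 60.0 min theta's target has fallen 9.1 points to 69.3%, and its share has grown to 29.4%. Beta still moves too: at 20.0 min its target stands at 84.5%, up 5.7 points, with a share of 13.4%.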